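The number I carried was 2.71 M⁻¹ h⁻¹: the specific rate κ, the first-order decay constant of the starting material per molar of reagent still left in both phases together.

| setting | west | south-east | flask |
|---|---|---|---|
| starting material | 0.20 M | 0.20 M | 0.20 M |
| reagent in the second phase | 0.42 M | 0.66 M | 0.300 M |
| remark | run made earlier | run made earlier |  |
| time |  |  | 6.0 h |
| volume of the second phase over the first |  |  | 1.0 |

- west (time / h: target / %, starting material / %): 0.667: 36.9, 56.8; 1.33: 50.7, 31.7; 2.00: 56.4, 19.3; 3.00: 60.4, 8.9; 4.00: 62.7, 5.0; 5.00: 62.4, 1.8
- south-east (time / h: target / %, starting material / %): 0.250: 22.8, 76.8; 0.667: 49.0, 39.8; 1.33: 62.0, 14.9; 2.00: 64.6, 6.4; 3.00: 64.9, 2.2; 4.00: 63.8, 0; 5.00: 62.4, 0.2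

(each reading ± 0.5 percentage points)

1. target and product in the second phase together at 6.0 h, in percent of the starting material charged
2. part of the starting material charged that has reacted at 6.0 h

- target is meant together with its product in the second phase
- in the second phase: reagent in the second phase, product in the second phase; everything else is in the first
- charges count per volume of the first phase; a concentration in a rate is the amount of a species over the volume of its own phase; every rate counts per litre of the first phase
- the earlier runs hold the two phases in the same ratio of volumes as the flask asked about

With charges b of reagent and c of starting material, a the fraction of starting material left, and one reagent used per starting material, freezing κ gives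

a = (b − c) / (b·E − c), with E = exp(κ(b − c)t).

Solved for κ, this gave 2.80 M⁻¹ h⁻¹ from the west run at 3.00 h and 2.63 M⁻¹ h⁻¹ from the south-east run at 2.00 h; I took the mean.

For the flask, reagent frozen at its charge (the pseudo-first-order case) bounded conversion from above:

a = exp(−κbt), conversion 99.2%.

Reagent frozen at b − c bounded it from below, at 80.4%. The full line tightened this:

E = 5.10, a = 7.52%, conversion 92.5%.

The west run at 5.00 h read 63.5% of the reacted starting material as target; frozen too, that gave y = 58.7%.

The forecast said 59.5% and 96%, with decay “about first order in reagent”, inside my bracket  and above my conversion.

The flask gave 58.3% and 93.0%.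

    reagent in the reaction phase ⇌ reagent in the second phase, rate k1*([reagent in the reaction phase] - [reagent in the second phase]/K1) per volume of the first phase (partition coefficient = 2.60, kL = 0.00200 s⁻¹)
    target → decomposed product (k = 1.30 × 10⁻⁴ s⁻¹)
    target ⇌ product in the second phase, rate k3*([target] - [product in the second phase]/K3) per volume of the first phase (partition coefficient = 25.0, kL = 4.80 × 10⁻⁴ s⁻¹)
    starting material + reagent in the reaction phase → target (k = 0.00300 M⁻¹ s⁻¹)
    target → over-reaction product (k = 1.00 × 10⁻⁴ s⁻¹)

At 6.00 h the flask held 0.0313 M of reagent in the reaction phase and 27.6% of its charge in the second phase, together 0.114 M. κ times that is 0.309 h⁻¹, my estimate of the decay constant of the remaining starting material; the scheme's rate constant for starting material + reagent in the reaction phase, times the reagent in the reaction phase alone, gives 0.338 h⁻¹ at that moment.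

The neighbour charged with 0.50 M of starting material has reagent as limiting reagent; the same line gives a = 40.9%. Computed, it left 41.4%, with y = 36.4%.

The runs were computed with made-up constants, and the scatter is random.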